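Two questions stand here, and both turn on a race between two clocks.

substrate 2.0 mM; reagent 1.90 mM; initiator 100 µM; time 5.0 h

- the target standing at 5.0 h, as a percentage of the substrate charged
- the isomer of the product standing at 5.0 h, as a percentage of the substrate charged

- in percentages every species weighs as the substrate in it: one ended chains A counts as two
- for target the idle adduct is counted in
- a step written with two of one species runs at k times the square of its concentration and takes two of it each time
- run time (flask): 5.0 h

    initiator → 2 initiating radical (k1 = 6.5 × 10⁻⁵ s⁻¹)
    substrate + initiating radical → capped initiator + first chain carrier (k2 = 1.3 × 10⁸ L mol⁻¹ s⁻¹)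
    reagent + first chain carrier → target + second chain carrier (k3 = 1.1 × 10⁶ L mol⁻¹ s⁻¹)
    substrate + second chain carrier → by-product + first chain carrier (k4 = 2.9 × 10⁶ L mol⁻¹ s⁻¹)
    2 first chain carrier → ended chains A (k5 = 2.2 × 10⁸ L mol⁻¹ s⁻¹)
    2 second chain carrier → ended chains B (k6 = 9.6 × 10⁶ L mol⁻¹ s⁻¹)
    reagent + target ⇌ idle adduct, settled at all times (K7 = 1000 L mol⁻¹)
    target ⇌ isomer of the product (K8 = 0.71, k8 = 0.087 s⁻¹)

The chain takes one reagent and one substrate per turn, and each initiating radical also caps one substrate. So in this flask the opposite outcome, reagent left standing with the substrate gone, needs the capping to eat the substrate excess before the chain has used the reagent. I reckon both clocks for this flask.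

At the charges, step 5 ends chains 176 times faster than step 6, so I balance radical supply against step 5 alone. That gives the first chain carrier at

x = sqrt(k1·cN/k5) = 5.44 nM.

The reagent then falls pseudo-first-order, with lifetime

τc = 1/(k3·x) = 2.79 min.

The excess is 0.100 mM. At the starting radical supply, which can only fall, capping needs

τm = (cA − cB)/(2·k1·cN) = 2.14 h.

The race number, the time to cap the excess over the lifetime of the reagent, is

ρ = τm/τc = 46.0.

The opposite outcome needs ρ near one or below, and this flask stands far above that. So the reagent is the limiting reagent, and the idle adduct gives back its target as the reagent falls. Step 8 relaxes on a scale of 11.5 s, shorter than τc, so it splits the product 1 : 0.71. I commit to 55.6 % target and 39.4 % isomer of the product.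

The forecast gives 55.6 % and 39.4 %, holding that “the reagent should be essentially used up well before 5 h”.

The simulated flask gives 55.6 % target and 39.4 % isomer of the product. At 0.500 h the capped initiator in this flask stands at 0.0221 mM, less than the excess, with 0.173 % of the charged reagent left. In the neighbouring flask with 0.76 mM of reagent, ρ is 570, so the reagent again goes first, and the same reckoning gives 22.2 % target and 15.8 % isomer of the product. That flask holds 22.2 % and 15.8 %.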